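**Strategy.** Everything rests on cutting the dihydrofuran ring of the benzofuran unit at O1–C7a and C2–C3. The key step exploits that C7a is ortho to C3a (carrying C3) and para to C5 (carrying the enone carbon), while C2 sits between O1 and the carbinol carbon. With C3 as ester, the C5 carbon as nitrile and C2 as the α-carbon of methyl glycolate, an SNAr/Dieckmann cascade on a fluorobenzoate makes both bonds and gives a flat 3-hydroxybenzofuran-2-carboxylate. Dearomatizing dynamic-kinetic hydrogenation then sets C2 and C3 (trans, 2R,3R); MeMgBr, nitrile reduction and a Claisen–Schmidt condensation with 3-prenylresacetophenone finish the chalcone.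

Key step: step 1

Remark: benzofuran numbering (O1, C2, C3, C3a, C4–C7, C7a) is used for the bicyclic unit throughout; compounds 1, 2, 11 and 12 are taken as commercially available.

**Step 1**
Reactants: 1 methyl 5-cyano-2-fluorobenzoate; 2 methyl glycolate
Product: 4 methyl 5-cyano-3-hydroxy-1-benzofuran-2-carboxylate, via aryloxyacetate diester 3 (not isolated)
Conditions: NaH (2.5 equiv), 2 (1.3 equiv), DME, 0 → 65 °C; then aq. HCl
Reagents that add atoms: none
Why: The sodium alkoxide of 2 adds at the C–F carbon to give a Meisenheimer adduct stabilized by the ortho ester and the para nitrile, and loss of fluoride forms the O1–C7a bond (diester 3); a second equivalent of base then forms the ester enolate at the OCH2 carbon, which attacks the neighbouring aryl ester carbonyl and expels methoxide, forming the C2–C3 bond. The closest known reaction type is the tandem SNAr/Dieckmann condensation of glycolates with 2-halo(hetero)aryl esters, which gives 3-hydroxybenzofuran- and 3-hydroxyfuropyridine-2-carboxylates. The furan ring closes in the 5-(enolexo)-exo-trig mode. No stereocentre is formed here, since the product is the flat enol; C2 and C3 are set in step 2. The step needs substitution at C–F to outrun attack at the esters and at the nitrile: the double activation of the fluoride secures this, the methyl/methyl ester match makes any transesterification degenerate, and deprotonation of the acidic product to its enolate should make the cascade irreversible.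

**Step 2**
Reactants: 4 methyl 5-cyano-3-hydroxy-1-benzofuran-2-carboxylate
Product: 6 methyl (2R,3R)-5-cyano-3-hydroxy-2,3-dihydro-1-benzofuran-2-carboxylate, via keto tautomer 5 (not isolated)
Conditions: [RuCl(C6H6)((R)-BINAP)]Cl (1 mol %), H2 (80 atm), CH2Cl2–MeOH 9:1, 50 °C
Reagents that add atoms: none
Why: Noyori Ru–BINAP hydrogenation with dynamic kinetic resolution of a cyclic α-substituted β-keto ester: the stereolabile keto tautomer 5 should racemize through enol 4 faster than it is reduced, (R)-BINAP should select the carbonyl face that gives the 3R carbinol, and the chelated ester should direct hydride cis to itself so that the trans-(2R,3R) isomer is expected, by analogy with 2-alkoxycarbonylcyclopentanones; the aryl nitrile should not be reduced under these conditions.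

**Step 3**
Reactants: 6 methyl (2R,3R)-5-cyano-3-hydroxy-2,3-dihydro-1-benzofuran-2-carboxylate
Product: 8 (2R,3R)-3-hydroxy-2-(2-hydroxypropan-2-yl)-2,3-dihydro-1-benzofuran-5-carbonitrile, via methyl ketone 7 (not isolated)
Conditions: MeMgBr (4 equiv), THF, −40 → 0 °C; aq. NH4Cl
Reagents that add atoms: methylmagnesium bromide, C[Mg]Br
Why: Double Grignard addition to the activated α-aryloxy ester via ketone 7 after deprotonation of the 3-OH; at low temperature the aryl nitrile, deactivated by the para oxygen, should survive, and no bond at C2 or C3 is broken, so the trans-(2R,3R) configuration should be retained.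

**Step 4**
Reactants: 8 (2R,3R)-3-hydroxy-2-(2-hydroxypropan-2-yl)-2,3-dihydro-1-benzofuran-5-carbonitrile
Product: 10 (2R,3R)-3-hydroxy-2-(2-hydroxypropan-2-yl)-2,3-dihydro-1-benzofuran-5-carbaldehyde, via aldimine 9 (not isolated)
Conditions: DIBAL-H (3.5 equiv), CH2Cl2, −78 → −20 °C; then aq. Rochelle salt and dilute citric acid, 0 °C
Reagents that add atoms: water, O
Why: DIBAL-H partial reduction of an aryl nitrile stops at the N-aluminium aldimine, which is hydrolysed to the aldehyde on mild work-up; the two hydroxyls only consume hydride as aluminium alkoxides, and the mild acid should spare the benzylic alcohol.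

**Step 5**
Reactants: 11 2,4-dihydroxyacetophenone; 12 prenyl bromide
Product: 13 1-[2,4-dihydroxy-3-(3-methylbut-2-enyl)phenyl]ethanone
Conditions: 12 (1.0 equiv), 10 % aq. KOH, 0 °C → rt
Reagents that add atoms: none
Why: C-alkylation of the resorcinol phenoxide in water, where solvation of oxygen favours carbon attack and C3 between the two oxygens is the most nucleophilic ring carbon; the 3-prenyl isomer should be the main C-alkylated product and would be separated from the 5-prenyl and O-prenyl isomers by chromatography.

**Step 6**
Reactants: 13 1-[2,4-dihydroxy-3-(3-methylbut-2-enyl)phenyl]ethanone; 10 (2R,3R)-3-hydroxy-2-(2-hydroxypropan-2-yl)-2,3-dihydro-1-benzofuran-5-carbaldehyde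
Product: 15 paratocarpin G, via β-hydroxy ketone 14 (not isolated)
Conditions: 50 % aq. KOH (excess), EtOH, N2, 0 °C → rt; then dilute HCl to pH 5 at 0 °C
Reagents that add atoms: none
Why: Claisen–Schmidt condensation: the methyl ketone enolate of the unprotected phenoxide adds to the non-enolizable aldehyde, and E1cB dehydration of 14 should give the conjugated (E)-enone as the thermodynamic isomer; the 2'-phenoxide should keep the chalcone open until cold acidification, and C2 and C3 are not α to a carbonyl, so they should not epimerize.

**Compound list**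
1 | methyl 5-cyano-2-fluorobenzoate | COC(=O)c1cc(C#N)ccc1F | starting material
2 | methyl glycolate | COC(=O)CO | starting material
3 | methyl 5-cyano-2-(2-methoxy-2-oxoethoxy)benzoate | COC(=O)COc1ccc(C#N)cc1C(=O)OC | intermediate (not isolated)
4 | methyl 5-cyano-3-hydroxy-1-benzofuran-2-carboxylate | COC(=O)c1oc2ccc(C#N)cc2c1O | intermediate
5 | methyl 5-cyano-3-oxo-2,3-dihydro-1-benzofuran-2-carboxylate (keto tautomer of 4, stereolabile) | COC(=O)C1Oc2ccc(C#N)cc2C1=O | intermediate (not isolated)
6 | methyl (2R,3R)-5-cyano-3-hydroxy-2,3-dihydro-1-benzofuran-2-carboxylate | N#Cc1ccc2c(c1)[C@@H](O)[C@H](C(=O)OC)O2 | intermediate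
7 | (2R,3R)-2-acetyl-3-hydroxy-2,3-dihydro-1-benzofuran-5-carbonitrile | N#Cc1ccc2c(c1)[C@@H](O)[C@H](C(C)=O)O2 | intermediate (not isolated)
8 | (2R,3R)-3-hydroxy-2-(2-hydroxypropan-2-yl)-2,3-dihydro-1-benzofuran-5-carbonitrile | N#Cc1ccc2c(c1)[C@@H](O)[C@H](C(C)(C)O)O2 | intermediate
9 | (2R,3R)-2-(2-hydroxypropan-2-yl)-5-(iminomethyl)-2,3-dihydro-1-benzofuran-3-ol (aldimine, present as its N-aluminium derivative) | N=Cc1ccc2c(c1)[C@@H](O)[C@H](C(C)(C)O)O2 | intermediate (not isolated)
10 | (2R,3R)-3-hydroxy-2-(2-hydroxypropan-2-yl)-2,3-dihydro-1-benzofuran-5-carbaldehyde | O=Cc1ccc2c(c1)[C@@H](O)[C@H](C(C)(C)O)O2 | intermediate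
11 | 2,4-dihydroxyacetophenone | CC(=O)c1ccc(O)cc1O | starting material
12 | prenyl bromide (1-bromo-3-methylbut-2-ene) | CC(C)=CCBr | starting material
13 | 1-[2,4-dihydroxy-3-(3-methylbut-2-enyl)phenyl]ethanone | CC(=O)c1ccc(O)c(CC=C(C)C)c1O | intermediate
14 | 1-[2,4-dihydroxy-3-(3-methylbut-2-enyl)phenyl]-3-hydroxy-3-[(2R,3R)-3-hydroxy-2-(2-hydroxypropan-2-yl)-2,3-dihydro-1-benzofuran-5-yl]propan-1-one (mixture of epimers at the new carbinol) | CC(C)=CCc1c(O)ccc(C(=O)CC(O)c2ccc3c(c2)[C@@H](O)[C@H](C(C)(C)O)O3)c1O | intermediate (not isolated)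
15 | paratocarpin G | CC(C)=CCc1c(O)ccc(C(=O)/C=C/c2ccc3c(c2)[C@@H](O)[C@H](C(C)(C)O)O3)c1O | target

**Total step count:** 6. **Longest linear sequence:** 5 (steps 1, 2, 3, 4, 6).

**Steps most likely to fail**

Step 2. The aromatic enol may be reduced only slowly, the nitrile may slow the catalyst, and the facial or cis/trans selectivity of the dynamic kinetic resolution may be poor on this benzo-fused oxacycle. Fallback, setting out from 4:
- Noyori–Ikariya transfer hydrogenation with dynamic kinetic resolution (RuCl(p-cymene)[(R,R)-TsDPEN], HCO2H/Et3N) should give the cis isomer methyl (2R,3S)-5-cyano-3-hydroxy-2,3-dihydro-1-benzofuran-2-carboxylate F1.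
- Mitsunobu inversion at C3 (PPh3, DIAD, benzoic acid, THF, 0 °C) would give methyl (2R,3R)-3-(benzoyloxy)-5-cyano-2,3-dihydro-1-benzofuran-2-carboxylate F2.
- Excess MeMgBr (THF, −40 → 0 °C) would convert the methyl ester into the tertiary carbinol and cleave the benzoate in the same flask, coming back to the route at 8.

Step 5. Alkylation may be spread over C3, C5 and the oxygens, so regioselectivity may be poor and 13 hard to separate. Fallback, setting out from 11:
- Selective 4-O-alkylation with 3-chloro-3-methylbut-1-yne (K2CO3, KI, CuI cat., acetone, reflux) would give 1-[2-hydroxy-4-(2-methylbut-3-yn-2-yloxy)phenyl]ethanone F3.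
- Lindlar semi-hydrogenation would give 1-[2-hydroxy-4-(2-methylbut-3-en-2-yloxy)phenyl]ethanone F4.
- Aromatic Claisen rearrangement (N,N-diethylaniline, 190 °C) should then deliver the prenyl group to C3, the position between the two oxygens, coming back to the route at 13.

Step 6. Enolization of the doubly deprotonated ketone may be sluggish, the aldehyde may undergo Cannizzaro disproportionation, and the chalcone may partly close to the flavanone on work-up. Fallback, setting out from 13:
- Protection of both phenols (NaH, MOMCl, DMF) would give 1-[2,4-bis(methoxymethoxy)-3-(3-methylbut-2-enyl)phenyl]ethanone F5.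
- Claisen–Schmidt condensation with 10 (KOH, EtOH, rt) would give the bis-MOM ether of paratocarpin G F6.
- Dilute HCl in MeOH at rt would remove the acetals, coming back to the route at 15.

**Further compounds**
F1 | step 2 | methyl (2R,3S)-5-cyano-3-hydroxy-2,3-dihydro-1-benzofuran-2-carboxylate | N#Cc1ccc2c(c1)[C@H](O)[C@H](C(=O)OC)O2
F2 | step 2 | methyl (2R,3R)-3-(benzoyloxy)-5-cyano-2,3-dihydro-1-benzofuran-2-carboxylate | N#Cc1ccc2c(c1)[C@@H](OC(=O)c3ccccc3)[C@H](C(=O)OC)O2
F3 | step 5 | 1-[2-hydroxy-4-(2-methylbut-3-yn-2-yloxy)phenyl]ethanone | CC(=O)c1ccc(OC(C)(C)C#C)cc1O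
F4 | step 5 | 1-[2-hydroxy-4-(2-methylbut-3-en-2-yloxy)phenyl]ethanone | CC(=O)c1ccc(OC(C)(C)C=C)cc1O
F5 | step 6 | 1-[2,4-bis(methoxymethoxy)-3-(3-methylbut-2-enyl)phenyl]ethanone | CC(=O)c1ccc(OCOC)c(CC=C(C)C)c1OCOC
F6 | step 6 | paratocarpin G bis(methoxymethyl) ether | CC(C)=CCc1c(OCOC)ccc(C(=O)/C=C/c2ccc3c(c2)[C@@H](O)[C@H](C(C)(C)O)O3)c1OCOC
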